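**Plan**

1. Retrosynthesis (oxolane numbered O1, C2 = CH–3,4-dimethoxyphenyl, C3, C4, C5 = CH–3,4,5-trimethoxyphenyl): the C3 methyl is traced back to one ester of a C3 gem-diester (CH3 ← CH2OTs ← CH2OH ← CO2Me). The ring bonds O1–C5 and C2–C3 are then cut together, leaving 3,4-dimethoxybenzaldehyde (O1=C2) and a cis-2-methyl-3-arylcyclopropane-1,1-diester (C3–C4–C5), itself from a Z-propenylarene and a malonate carbene.
2. Enabling feature: O1–C2(aryl) is a latent aryl aldehyde C=O, C5 carries a cation-stabilising aryl group, and C3 carries a carbon substituent that can descend from a malonate. This is the donor–acceptor pattern of an arylcyclopropane diester, and the 2,5-cis diaryl relation is the innate outcome of inserting C=O into that three-membered ring.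
3. Forward: Z-retentive Suzuki coupling, then enantioselective copper-carbene cyclopropanation, then Lewis-acid ring expansion of the cyclopropane with the aldehyde to the fully substituted oxolane, then dealkoxycarbonylation with equilibration, then ester to methyl.
4. Stereochemistry: the catalytic cyclopropanation sets both cyclopropane centres (cis from the Z geometry, absolute sense from the ligand). The ring expansion inverts the benzylic centre (giving 4,5-trans) and sets C2 (2,5-cis) by substrate control. C3 is set thermodynamically (ester trans to the C2 aryl group, cis to the C4 methyl).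

Key step: step 4

Remark on the chemistry: L* in step 3 is a C2-symmetric bis(4-phenyloxazoline) whose bridging carbon carries two arylmethyl side arms. It is assumed that one antipode of L* (both are made from commercial phenylglycinol) delivers the carbene to the alkene face that gives the (2S,3S)-cyclopropane.

**Route**

Step 1
Reactants: 1 5-bromo-1,2,3-trimethoxybenzene; 2 (Z)-prop-1-en-1-ylboronic acid
Product: 3 1,2,3-trimethoxy-5-[(1Z)-prop-1-en-1-yl]benzene
Conditions: Pd(PPh3)4 (5 mol %), K2CO3, 1,4-dioxane/H2O, 80 °C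
Reagents that add atoms: none
Why: Suzuki–Miyaura cross-coupling, in which transmetalation and reductive elimination at palladium retain the alkene geometry, so the Z-propenyl group should be transferred intact to the aryl bromide.

Step 2
Reactants: 4 dimethyl malonate; 5 (diacetoxyiodo)benzene
Product: 6 dimethyl 2-(phenyl-λ3-iodanylidene)propanedioate
Conditions: KOH, MeCN, 0 °C
Reagents that add atoms: none
Why: Base-mediated condensation of an active methylene compound with a trivalent iodine diacetate (ligand exchange at iodine, then deprotonation) is the standard preparation of malonate iodonium ylides, which act as reactive diazomalonate surrogates.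

Step 3
Reactants: 3 1,2,3-trimethoxy-5-[(1Z)-prop-1-en-1-yl]benzene; 6 dimethyl 2-(phenyl-λ3-iodanylidene)propanedioate
Product: 7 dimethyl (2S,3S)-2-methyl-3-(3,4,5-trimethoxyphenyl)cyclopropane-1,1-dicarboxylate
Conditions: Cu(MeCN)4PF6 (10 mol %), L* (12 mol %), 4 Å MS, toluene, 0 °C → rt
Reagents that add atoms: none
Why: Enantioselective copper-catalysed cyclopropanation of a 1,2-disubstituted alkene with a malonate iodonium ylide, in which the electrophilic copper carbene adds to the electron-rich Z-alkene in a concerted syn fashion (aryl and methyl stay cis) and the bis(oxazoline) pocket selects the alkene face, setting both stereocentres in one event.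

Step 4
Reactants: 7 dimethyl (2S,3S)-2-methyl-3-(3,4,5-trimethoxyphenyl)cyclopropane-1,1-dicarboxylate; 8 3,4-dimethoxybenzaldehyde
Product: 9 dimethyl (2R,4R,5R)-2-(3,4-dimethoxyphenyl)-4-methyl-5-(3,4,5-trimethoxyphenyl)oxolane-3,3-dicarboxylate
Conditions: 8 (3 equiv), Sn(OTf)2 (5 mol %), CH2Cl2, 0 °C → rt, short reaction time
Reagents that add atoms: none
Why: Sn(OTf)2 chelates the malonate and polarises the C1–C3 bond of 7; the carbonyl oxygen of 8 then attacks the benzylic carbon C3 from the backside in an SN2-like event on an intimate ion pair, opening the three-membered ring with inversion to an (E)-oxocarbenium ion tethered to a tin malonate enolate, which collapses by C–C bond formation between the malonate carbon and the oxocarbenium carbon. The closest known reaction type is the Lewis acid-catalysed (3+2) annulation of aldehydes with 2-arylcyclopropane-1,1-diesters, a two-atom ring expansion of cyclopropane to oxolane that is known to proceed with inversion at the donor carbon. The oxolane ring closes in the second stage by a 5-(enolexo)-endo-trig attack of the enolate carbon on the cationic C=O+ unit. Of the ring stereocentres of 9, C5 arises from cyclopropane C3 with inversion, so the cis aryl/methyl relation of 7 becomes 4,5-trans; C4 is the untouched methyl-bearing carbon of 7; and the new centre C2 is set by substrate control in an envelope transition state in which both aryl groups are pseudo-equatorial and end up 2,5-cis. The step needs substitution with inversion to outrun ionisation of the benzylic C–C bond (which would isomerise 7 to its trans isomer and lead to the 4,5-cis series); this should be secured by the 3,4,5-trimethoxyphenyl donor, whose twisted para-methoxy group and two meta-methoxy groups make it a weaker cation stabiliser than a 4-alkoxyphenyl group, and by the electron-rich, strongly nucleophilic aldehyde used in excess, and since C4 is a spectator any leakage can only give diastereomers and never the enantiomer.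

Step 5
Reactants: 9 dimethyl (2R,4R,5R)-2-(3,4-dimethoxyphenyl)-4-methyl-5-(3,4,5-trimethoxyphenyl)oxolane-3,3-dicarboxylate
Product: 11 methyl (2S,3S,4R,5R)-2-(3,4-dimethoxyphenyl)-4-methyl-5-(3,4,5-trimethoxyphenyl)oxolane-3-carboxylate, via 3-epi monoester 10 (not isolated)
Conditions: LiCl, H2O, DMSO, 150 °C; then NaOMe (cat.), MeOH, 60 °C
Reagents that add atoms: none
Why: Krapcho dealkoxycarbonylation (chloride SN2 at an ester methyl, loss of CO2, protonation of the ester enolate) followed by base equilibration through the same enolate should set C3 under thermodynamic control with the ester trans to the bulkier C2 aryl group and cis to the C4 methyl, while ring opening by β-elimination of the ring oxygen is stereoelectronically disfavoured because the C2–O1 bond lies in the nodal plane of the exocyclic enolate.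

Step 6
Reactants: 11 methyl (2S,3S,4R,5R)-2-(3,4-dimethoxyphenyl)-4-methyl-5-(3,4,5-trimethoxyphenyl)oxolane-3-carboxylate
Product: 12 [(2S,3R,4R,5R)-2-(3,4-dimethoxyphenyl)-4-methyl-5-(3,4,5-trimethoxyphenyl)oxolan-3-yl]methanol
Conditions: LiAlH4, THF, 0 °C; Fieser work-up
Reagents that add atoms: none
Why: Hydride reduction of an ester to the primary alcohol, which at low temperature does not enolise C3 and leaves the aryl methyl ethers and the ring untouched.

Step 7
Reactants: 12 [(2S,3R,4R,5R)-2-(3,4-dimethoxyphenyl)-4-methyl-5-(3,4,5-trimethoxyphenyl)oxolan-3-yl]methanol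
Product: 13 [(2S,3R,4R,5R)-2-(3,4-dimethoxyphenyl)-4-methyl-5-(3,4,5-trimethoxyphenyl)oxolan-3-yl]methyl 4-methylbenzenesulfonate
Conditions: TsCl, Et3N, DMAP (cat.), CH2Cl2, 0 °C → rt
Reagents that add atoms: 4-methylbenzenesulfonyl chloride, Cc1ccc(cc1)S(Cl)(=O)=O
Why: DMAP-catalysed sulfonylation of an unhindered primary alcohol turns the hydroxyl into a leaving group without touching any stereocentre.

Step 8
Reactants: 13 [(2S,3R,4R,5R)-2-(3,4-dimethoxyphenyl)-4-methyl-5-(3,4,5-trimethoxyphenyl)oxolan-3-yl]methyl 4-methylbenzenesulfonate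
Product: 14 (2S,3S,4R,5R)-2-(3,4-dimethoxyphenyl)-3,4-dimethyl-5-(3,4,5-trimethoxyphenyl)oxolane
Conditions: LiEt3BH, THF, 0 °C → rt
Reagents that add atoms: none
Why: Reductive deoxygenation by SN2 hydride displacement of a primary tosylate at the exocyclic carbon should convert CH2OTs into the C3 methyl group with no ring stereocentre involved.

**Compound list**

1 | 5-bromo-1,2,3-trimethoxybenzene | COc1cc(Br)cc(OC)c1OC | starting material
2 | (Z)-prop-1-en-1-ylboronic acid | C/C=C\B(O)O | starting material
3 | 1,2,3-trimethoxy-5-[(1Z)-prop-1-en-1-yl]benzene | C/C=C\c1cc(OC)c(OC)c(OC)c1 | intermediate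
4 | dimethyl malonate (dimethyl propanedioate) | COC(=O)CC(=O)OC | starting material
5 | (diacetoxyiodo)benzene | CC(=O)OI(OC(C)=O)c1ccccc1 | starting material
6 | dimethyl 2-(phenyl-λ3-iodanylidene)propanedioate (malonate iodonium ylide) | COC(=O)[C-]([I+]c1ccccc1)C(=O)OC | intermediate
7 | dimethyl (2S,3S)-2-methyl-3-(3,4,5-trimethoxyphenyl)cyclopropane-1,1-dicarboxylate (aryl and methyl cis) | COc1cc([C@@H]2[C@H](C)C2(C(=O)OC)C(=O)OC)cc(OC)c1OC | intermediate
8 | 3,4-dimethoxybenzaldehyde | COc1ccc(C=O)cc1OC | starting material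
9 | dimethyl (2R,4R,5R)-2-(3,4-dimethoxyphenyl)-4-methyl-5-(3,4,5-trimethoxyphenyl)oxolane-3,3-dicarboxylate (2,5-cis, 4,5-trans) | COc1ccc([C@H]2O[C@@H](c3cc(OC)c(OC)c(OC)c3)[C@H](C)C2(C(=O)OC)C(=O)OC)cc1OC | intermediate
10 | methyl (2S,3R,4R,5R)-2-(3,4-dimethoxyphenyl)-4-methyl-5-(3,4,5-trimethoxyphenyl)oxolane-3-carboxylate (3-epimer, ester cis to the C2 aryl; not isolated) | COc1ccc([C@H]2O[C@@H](c3cc(OC)c(OC)c(OC)c3)[C@H](C)[C@H]2C(=O)OC)cc1OC | intermediate
11 | methyl (2S,3S,4R,5R)-2-(3,4-dimethoxyphenyl)-4-methyl-5-(3,4,5-trimethoxyphenyl)oxolane-3-carboxylate (ester trans to the C2 aryl, cis to the C4 methyl) | COc1ccc([C@H]2O[C@@H](c3cc(OC)c(OC)c(OC)c3)[C@H](C)[C@@H]2C(=O)OC)cc1OC | intermediate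
12 | [(2S,3R,4R,5R)-2-(3,4-dimethoxyphenyl)-4-methyl-5-(3,4,5-trimethoxyphenyl)oxolan-3-yl]methanol | COc1ccc([C@H]2O[C@@H](c3cc(OC)c(OC)c(OC)c3)[C@H](C)[C@@H]2CO)cc1OC | intermediate
13 | [(2S,3R,4R,5R)-2-(3,4-dimethoxyphenyl)-4-methyl-5-(3,4,5-trimethoxyphenyl)oxolan-3-yl]methyl 4-methylbenzenesulfonate | COc1ccc([C@H]2O[C@@H](c3cc(OC)c(OC)c(OC)c3)[C@H](C)[C@@H]2COS(=O)(=O)c4ccc(C)cc4)cc1OC | intermediate
14 | (2S,3S,4R,5R)-2-(3,4-dimethoxyphenyl)-3,4-dimethyl-5-(3,4,5-trimethoxyphenyl)oxolane | COc1ccc([C@H]2O[C@@H](c3cc(OC)c(OC)c(OC)c3)[C@H](C)[C@@H]2C)cc1OC | target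

**Summary**

Total step count: 8. Longest linear sequence: 7 steps (1, 3, 4, 5, 6, 7, 8); step 2 is a one-step side branch.

**Steps most likely to fail**

Step 4. The process at risk is loss of stereochemical fidelity at the benzylic cyclopropane carbon: reversible Lewis-acid ring opening could isomerise the cis-cyclopropane before the weakly nucleophilic aldehyde captures it, and the acid could later equilibrate the benzylic ring positions of the product. The fallback sets out from 7 and returns at 9, and makes the two ring bonds in separate operations. Cyclopropane 7 is opened with 3,4-dimethoxybenzyl alcohol under Cu(OTf)2 catalysis (CH2Cl2, rt). This SN2-type ring opening of a donor–acceptor cyclopropane by an alcohol needs a milder acid than aldehyde capture and likewise inverts the benzylic carbon, giving dimethyl 2-[(1R,2R)-1-[(3,4-dimethoxyphenyl)methoxy]-1-(3,4,5-trimethoxyphenyl)propan-2-yl]propanedioate F1. Oxidation of the dimethoxybenzylic CH2 group of F1 with DDQ (In(OTf)3 cat., 4 Å MS, CH2Cl2, 0 °C → rt) generates the same oxocarbenium ion as in step 4, and the tethered malonate closes the ring in an intramolecular cross-dehydrogenative coupling to 9.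

Step 5. The process at risk is insufficient thermodynamic discrimination between the two C3 epimers during equilibration, or slow base-induced erosion of the ring. The fallback sets out from 9 and returns at 14. It replaces protonation by differentiation of the two diastereotopic esters and a stereoretentive excision of one carbon.
- Hydrolysis of the less hindered ester (trans to the C2 aryl group) with KOH (1.1 equiv, MeOH/THF/H2O, rt) gives (2R,3R,4R,5R)-2-(3,4-dimethoxyphenyl)-3-(methoxycarbonyl)-4-methyl-5-(3,4,5-trimethoxyphenyl)oxolane-3-carboxylic acid F2.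
- Chemoselective reduction of the acid with BH3·SMe2 (THF, 0 °C → rt) gives methyl (2R,3S,4R,5R)-2-(3,4-dimethoxyphenyl)-3-(hydroxymethyl)-4-methyl-5-(3,4,5-trimethoxyphenyl)oxolane-3-carboxylate F3.
- Tosylation (TsCl, pyridine, DMAP) gives methyl (2R,3S,4R,5R)-2-(3,4-dimethoxyphenyl)-4-methyl-3-{[(4-methylbenzenesulfonyl)oxy]methyl}-5-(3,4,5-trimethoxyphenyl)oxolane-3-carboxylate F4.
- Excess LiEt3BH (THF, reflux) reduces both the tosylate to methyl and the remaining ester to the carbinol, giving [(2R,3S,4R,5R)-2-(3,4-dimethoxyphenyl)-3,4-dimethyl-5-(3,4,5-trimethoxyphenyl)oxolan-3-yl]methanol F5.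
- Dess–Martin oxidation gives (2R,3R,4R,5R)-2-(3,4-dimethoxyphenyl)-3,4-dimethyl-5-(3,4,5-trimethoxyphenyl)oxolane-3-carbaldehyde F6.
- Tsuji–Wilkinson decarbonylation with RhCl(PPh3)3 (1 equiv, PhCN, 130 °C) replaces the formyl group by hydrogen with retention of configuration and should give 14 directly.

Step 3. The process at risk is poor facial discrimination of the Z-alkene by the chiral copper carbene (low enantiomeric purity), or partial loss of the cis relationship. The fallback sets out from 3 and 6 and returns at 7, moving enantiocontrol from catalysis to resolution. Stereospecific but racemic carbene transfer with Rh2(esp)2 (1 mol %, CH2Cl2, rt) gives 7 together with its enantiomer, dimethyl (2R,3R)-2-methyl-3-(3,4,5-trimethoxyphenyl)cyclopropane-1,1-dicarboxylate F7. The two are separated by preparative chromatography on a chiral stationary phase, and 7 is carried on.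

**Further compounds**

F1 | step 4 | dimethyl 2-[(1R,2R)-1-[(3,4-dimethoxyphenyl)methoxy]-1-(3,4,5-trimethoxyphenyl)propan-2-yl]propanedioate | COc1ccc(CO[C@@H](c2cc(OC)c(OC)c(OC)c2)[C@H](C)C(C(=O)OC)C(=O)OC)cc1OC
F2 | step 5 | (2R,3R,4R,5R)-2-(3,4-dimethoxyphenyl)-3-(methoxycarbonyl)-4-methyl-5-(3,4,5-trimethoxyphenyl)oxolane-3-carboxylic acid | COc1ccc([C@H]2O[C@@H](c3cc(OC)c(OC)c(OC)c3)[C@H](C)[C@]2(C(=O)OC)C(=O)O)cc1OC
F3 | step 5 | methyl (2R,3S,4R,5R)-2-(3,4-dimethoxyphenyl)-3-(hydroxymethyl)-4-methyl-5-(3,4,5-trimethoxyphenyl)oxolane-3-carboxylate | COc1ccc([C@H]2O[C@@H](c3cc(OC)c(OC)c(OC)c3)[C@H](C)[C@]2(C(=O)OC)CO)cc1OC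
F4 | step 5 | methyl (2R,3S,4R,5R)-2-(3,4-dimethoxyphenyl)-4-methyl-3-{[(4-methylbenzenesulfonyl)oxy]methyl}-5-(3,4,5-trimethoxyphenyl)oxolane-3-carboxylate | COc1ccc([C@H]2O[C@@H](c3cc(OC)c(OC)c(OC)c3)[C@H](C)[C@]2(C(=O)OC)COS(=O)(=O)c4ccc(C)cc4)cc1OC
F5 | step 5 | [(2R,3S,4R,5R)-2-(3,4-dimethoxyphenyl)-3,4-dimethyl-5-(3,4,5-trimethoxyphenyl)oxolan-3-yl]methanol | COc1ccc([C@H]2O[C@@H](c3cc(OC)c(OC)c(OC)c3)[C@H](C)[C@]2(CO)C)cc1OC
F6 | step 5 | (2R,3R,4R,5R)-2-(3,4-dimethoxyphenyl)-3,4-dimethyl-5-(3,4,5-trimethoxyphenyl)oxolane-3-carbaldehyde | COc1ccc([C@H]2O[C@@H](c3cc(OC)c(OC)c(OC)c3)[C@H](C)[C@]2(C=O)C)cc1OC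
F7 | step 3 | dimethyl (2R,3R)-2-methyl-3-(3,4,5-trimethoxyphenyl)cyclopropane-1,1-dicarboxylate | COc1cc([C@H]2[C@@H](C)C2(C(=O)OC)C(=O)OC)cc(OC)c1OC
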